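We decide to carry one number through this flask: the share of the open intermediate that the first nucleophile takes in competition with the second.

- green: starting material 0.11 M; first nucleophile 0.16 M; second nucleophile 0.055 M; capture agent 0.033 M; run made earlier
- flask: starting material 0.11 M; first nucleophile 0.104 M; second nucleophile 0.0550 M; capture agent 0.0330 M; time 2.5 d

green run (percent of the starting material charged)

| time / h | target / % | starting material / % |
|---|---|---|
| 0.500 | 9.8 | 85.6 |
| 1.50 | 19.9 | 62.9 |
| 3.00 | 25.6 | 38.4 |
| 4.00 | 27.8 | 26.6 |
| 6.00 | 26.9 | 15.4 |

(each reading ± 1 percentage point)

- the best time, 2.5 d at the latest, for target
- the amount of target, in percent of the starting material charged, at that time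

- percent here means starting material units held: one side product counts as two
- the numbers in the tables scatter by 1 percentage point (one standard deviation)
- steps that have been proposed: starting material -> open intermediate; first nucleophile + open intermediate -> target; second nucleophile + open intermediate -> other capture product; open intermediate + capture agent -> trapped intermediate; target <-> isomer of the product; starting material + target -> side product

In the proposed steps, starting material opens by itself. The open intermediate then meets the first nucleophile (giving target), the second nucleophile or the capture agent, and target drains to its isomer and, with starting material, to side product.

The first green reading gives 0.681 of target per starting material consumed. If the nucleophiles compete in proportion to concentration, that reading means a rate-constant ratio ρ, first over second, of 0.732. With charges B and D, this flask then has the share s = ρB/(ρB + D), which is 0.581.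

No proposed opening or drain step contains a nucleophile, so we scale the green peak reading, 27.8%, by the ratio of shares. That gives 23.7%, which we place near the two highest green readings, at 0.17 d and 0.25 d.

But that first reading has scatter, and target has already begun to drain by then, so the green share may be higher. Try 0.750: s becomes 0.661, and our scaled peak moves to 24.5%.

A second doubt: the first nucleophile is charged at 0.945 equivalents, so might it be the limiting reagent? Its balance suggests not. If each unit of starting material opens and s holds throughout, starting material asks for 0.0639 M of it, less than its charge, which leaves about 38.6% of that charge.

The forecast gave 24% at 0.19 d, holding that "The peak time depends on the decay and drain rates, not on the first nucleophile".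

The flask gives 24.8% at 0.205 d. At the end this flask holds 41.5% of the first nucleophile's charge and 43.3% of the second's, the first more than our balance left.

    starting material → open intermediate (k = 0.270 h⁻¹)
    first nucleophile + open intermediate → target (k = 2100 M⁻¹ h⁻¹)
    second nucleophile + open intermediate → other capture product (k = 2000 M⁻¹ h⁻¹)
    open intermediate + capture agent → trapped intermediate (k = 3.10 M⁻¹ h⁻¹)
    target ⇌ isomer of the product (K = 3.70, k = 0.0890 h⁻¹)
    starting material + target → side product (k = 2.80 M⁻¹ h⁻¹)

In this flask at 0.0866 d, target is made 1.88 times faster than it is used up, and its forward step to the isomer runs at 0.55 of its step to side product, so slower. At the end of this flask, side product stands at 32.7% of the starting material charged, more than the isomer's 30.6%.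

In the neighbour charged with 0.44 M of starting material, the same nucleophile charges give the same s at the start, so the demand reckoned with that s is 0.255 M, more than the first nucleophile's charge. That neighbour ends with 0% of the first nucleophile's charge and with open intermediate at 36.5% of the starting material charged, and its best target is 10.4%.

The numbers in the tables come from a simulation with made-up constants; noise was put on by code.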